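## Structural features

The target is an isoflavanone: benzene ring A is fused to the dihydropyranone ring C (O1, C2, C3, C4, C4a, C8a), and benzene ring B is attached through C1' to C3. Ring A carries a free hydroxyl at C7 and a prenyl group at C6; ring B carries a free hydroxyl at C4' and a prenyl group at C3', so each prenyl group sits ortho to a phenol. C3 is the only stereocentre, (S), with no stereogenic neighbour in the target; in the intermediates a temporary carbinol centre at C4 stands next to it. C3 is tertiary, benzylic to ring B and α to the C4 ketone, so its C–H bond is acidic and the centre racemises under base once ketone and aryl group are both present. The fragile groups are the two ortho-prenylphenol units (acid closes them to dimethylchromans, oxidants give chromenes, hydrogenation saturates them), the free phenols and the enolisable ketone. The real difficulty is therefore to set C3 as one enantiomer and carry it to the end without base or acid acting on the finished isoflavanone. The key step uses the substitution pattern of ring B: C1' and C2' come from the α-carbon and the carbonyl carbon of an acetaldehyde side chain on C3. C3' to C6' come from a four-carbon ynone whose carbonyl carbon becomes C4'–OH and whose α'-carbon, already carrying the prenyl group, becomes C3'.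

## Logic of the disconnections

**21 to 20.** The O7–Si and O4'–Si bonds are cut first. Both phenols stay silylated to the end because free phenols would not tolerate the oxidation that creates the C4 ketone, and because fluoride removes silyl groups without acid, hydrogen or oxidant. The skeleton is not simplified, but the two delicate operations are separated. The demand on the forward step is a fluoride source that is not basic, since the C3–H bond of 20 and 21 is benzylic and α to the ketone.

**20 to 19, 18 and 17.** The C4 carbonyl is taken back to a cis C4 carbinol, this to its triethylsilyl ether, and the O4' silyl ether to the free phenol. With C4 at the sp3 level the C3–H bond is not acidic, so C3 is configurationally safe while ring B is built. The forward steps must cleave one alkyl silyl ether in the presence of two aryl silyl ethers (acidic fluoride favours the alkyl Si–O bond) and must oxidise without base.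

**17 to 11 and 14.** The bonds C1'–C6' and C2'–C3' of ring B are cut. This removes a whole aromatic ring together with its hydroxyl and prenyl group and leaves a C3 acetaldehyde side chain and a small ynone; the ynone supplies the aromatic oxidation level, so no dehydrogenation is needed. The forward step must add the aldehyde α-carbon to the alkyne terminus and close the ring only through the α'-methylene, without touching C3. The O7 group of 11 is a triisopropylsilyl ether, not a smaller silyl ether, because this oxygen is para to a carbonyl group during the basic steps before 11 and again in 20, and because the amine of the ring-forming step must not cleave it.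

**14 to 13 and 12.** The bond between the carbonyl carbon and the alkyne is cut, leading through the N-methoxy-N-methylamide 13 to ester 12. The amide stops the acetylide addition at the ketone stage; the forward quench must keep the released hydroxylamine away from the ynone.

**11 to 10, 9 and 7.** The aldehyde is taken back to a primary silyl ether, both silyl ethers to the cis diol 9, and the diol to keto ester 7. The cis hydroxy ester 8 that lies between 7 and 9 would close to a five-membered lactone if isolated, so the ester is reduced in the same flask and the aldehyde is regenerated later by oxidative desilylation of the primary ether of 10. The forward steps need hydride attack on C4 anti to the C3 side chain, with no enolisation at C3, and an oxidation that distinguishes a primary from a hindered secondary triethylsilyl ether.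

**7 to 6.** The C3–C4 bond is cut. Ring C and the stereocentre are traced to an achiral aldehyde tethered to an (E)-enoate, so C3 is set by a catalyst in the ring-closing step. The forward step needs high facial selectivity on the enoate and a product that does not enolise under the catalytic base.

**6 to 4 and 5.** The O1–C2 ether bond is cut, giving a salicylaldehyde and an allylic bromide. The phenoxide must react at the CH2Br carbon with retention of the E geometry.

**4 to 2 and 3, and 2 to 1.** The C6–prenyl bond is cut to an aryl bromide and a prenylstannane, and the O7–Si bond to the commercial bromoresorcinol aldehyde 1. The coupling comes before the etherification so that no allylic aryl ether is exposed to palladium; it must deliver the linear prenyl isomer. The silylation must select the unchelated 4-hydroxyl over the chelated 2-hydroxyl.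

## Other disconnections considered

**Alternative 1:** The cut runs through ring A itself (C7–C8, C4a–C8a and C6–C7), leading to the diazo enone (E)-1-diazo-7-methylocta-3,6-dien-2-one A1 and methoxyacetylene A2.

- **Forward key step:** irradiation of A1 would trigger a Wolff rearrangement to a vinylketene, which adds A2 in a (2+2) sense. The 4-vinylcyclobutenone opens (4π), recloses (6π) and tautomerises to 5-methoxy-2-(3-methylbut-2-enyl)phenol A3, a resorcinol with differentiated oxygens.
- **In its favour:** the prenyl group is placed by connectivity, with no allyl-metal regiochemistry and no tin. On this one point it is better than step 2 of the chosen plan.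
- **Against it here:** it builds a ring that can be bought correctly substituted as 1. A1 carries a skipped diene next to a diazo ketone, open to conjugation and intramolecular cyclopropanation. A2 is volatile and labile. After A3, silylation, para-formylation and a Lewis-acid O-demethylation next to a prenyl group would still be needed only to reach 4.
- **Comparison:** structurally it solves ring A regiochemistry, a minor problem, and leaves C3, ring C and ring B untouched. Mechanistically the pericyclic cascade is as predictable in regiochemistry as the enamine cascade, so the two are equal there, but it needs photochemical equipment. In step economy it is worse: several steps to A1 and three more from A3 to 4, against two steps from 1 to 4.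

**Alternative 2:** The cut is C3–C4, with the acceptor a ring B para-quinone methide. The precursor is the benzylic acetate A4, 1-[4-hydroxy-3-(3-methylbut-2-enyl)phenyl]-2-[2-formyl-4-(3-methylbut-2-enyl)-5-(triisopropylsilyloxy)phenoxy]ethyl acetate.

- **Forward key step:** a weak amine base would eliminate acetic acid from A4 to give quinone methide A5. The Breslow intermediate formed from the aldehyde and a chiral triazolylidene would add to the exocyclic carbon (C3), re-aromatising ring B and closing ring C to (S)-4'-hydroxy-6,3'-diprenyl-7-triisopropylsilyloxyisoflavanone A6.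
- **In its favour:** it is convergent (rings A and B are joined by one etherification). C3 is set and ring C closed directly at the ketone oxidation level with ring B in place, leaving one desilylation. In step economy it is clearly better than the chosen plan, roughly half the length, and it avoids the reduction and reoxidation at C4.
- **Against it here:** A5 has only one ortho substituent and no bulky flanking groups, so dimerisation, recapture by acetate or amine, and addition of the free carbene (a catalyst sink) all compete. Facial discrimination in a 1,6-addition to a flat exocyclic carbon has less precedent than addition to an enoate. A6 is formed with its doubly activated C3–H in the presence of base and carbene, so selectivity could erode as it forms, and A6 must still pass through fluoride.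
- **Comparison:** mechanistically the two plans are equal in the carbon–carbon bond-forming event (same Breslow intermediate, same C3–C4 bond, same catalyst class). Structurally the chosen plan forms C3 next to a CH2CO2Et group, where the C–H is much less acidic, and hides the ketone at once. This was preferred over the shorter route because configurational safety at C3 is the main problem of this target.

**Alternative 3:** The cut is C4a–C8a, C5–C6 and C7–C8, leading to the tethered diyne A7 (an ethynyl ether at the O1 end, a propargylic triethylsilyl ether at the C4 end, ring B already on C3) and the siloxyalkyne A8, triisopropyl[(5-methylhex-4-en-1-yn-1-yl)oxy]silane.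

- **Forward key step:** [Rh(cod)2]BF4 with a bisphosphine would join A7 and A8 in a (2+2+2) cycloaddition, closing rings A and C together to the trans isoflavan-4-ol tris-silyl ether A9.
- **In its favour:** ring A appears fully substituted in one step, with no aryl halide coupling and no selective phenol protection. The plan is convergent. The endgame from A9 is the same as from 18, so the two plans are equal there.
- **Against it here:** the orientation of A8 relative to the unsymmetrical diyne decides whether prenyl ends on C6 or C7, and it rests on catalyst and ligand, not on connectivity. The terminal ynol ether of A7 is prone to hydration and thermal ketene formation. The prenyl alkenes may compete for the metal. The C3 and C4 centres of A7 must be set in an open chain that already carries the ring B prenylphenol.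
- **Comparison:** structurally it is more ambitious (two rings at once) and better in convergence. Mechanistically its regiocontrol is less secure than in the chosen step, where the ring B pattern follows from which atoms are bonded. In step economy it is probably comparable, because A7 needs its own asymmetric sequence and the three-step oxidation and deprotection endgame remains.

Key step: step 10

Assumption: the enantiomer of the aminoindanol-derived triazolium salt in step 4 is taken to be the one whose facial preference gives (3S)-7; the antipodal salt is equally accessible if the sense proves opposite.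

## Route

Step 1
Reactants: 1 5-bromo-2,4-dihydroxybenzaldehyde
Product: 2 5-bromo-2-hydroxy-4-(triisopropylsilyloxy)benzaldehyde
Conditions: i-Pr3SiCl (1.05 equiv), imidazole, CH2Cl2, 0 → 23 °C
Reagents that add atoms: chlorotriisopropylsilane, CC(C)[Si](Cl)(C(C)C)C(C)C
Why: Regioselective O-silylation: the 2-hydroxyl is held in a hydrogen bond to the formyl group, so the more acidic, unchelated 4-hydroxyl should react first. The bulky triisopropylsilyl group is chosen because this aryl ether is para to a carbonyl group in the basic steps that follow.

Step 2
Reactants: 2 5-bromo-2-hydroxy-4-(triisopropylsilyloxy)benzaldehyde; 3 tributyl(3-methylbut-2-enyl)stannane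
Product: 4 2-hydroxy-5-(3-methylbut-2-enyl)-4-(triisopropylsilyloxy)benzaldehyde
Conditions: Pd(PPh3)4 (5 mol%), toluene, 100 °C
Reagents that add atoms: none
Why: Stille cross-coupling: zerovalent palladium inserts into the Ar–Br bond, the allylic stannane transmetalates, and reductive elimination at the less hindered terminus of the η3-prenyl ligand should give the linear prenyl arene. The neutral conditions leave phenol, aldehyde and aryl silyl ether alone, and running this before the etherification keeps allylic aryl ethers away from palladium.

Step 3
Reactants: 4 2-hydroxy-5-(3-methylbut-2-enyl)-4-(triisopropylsilyloxy)benzaldehyde; 5 ethyl (E)-4-bromobut-2-enoate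
Product: 6 ethyl (E)-4-[2-formyl-4-(3-methylbut-2-enyl)-5-(triisopropylsilyloxy)phenoxy]but-2-enoate
Conditions: K2CO3, acetone, 23 °C
Reagents that add atoms: none
Why: Williamson etherification by SN2 displacement at the primary allylic bromide. Mild carbonate in acetone should preserve the E-enoate and the triisopropylsilyl ether.

Step 4
Reactants: 6 ethyl (E)-4-[2-formyl-4-(3-methylbut-2-enyl)-5-(triisopropylsilyloxy)phenoxy]but-2-enoate
Product: 7 ethyl 2-[(3S)-6-(3-methylbut-2-enyl)-4-oxo-7-(triisopropylsilyloxy)chroman-3-yl]acetate
Conditions: aminoindanol-derived N-pentafluorophenyl triazolium tetrafluoroborate (10 mol%), KN(SiMe3)2 (9 mol%), toluene, 23 °C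
Reagents that add atoms: none
Why: Asymmetric intramolecular Stetter reaction of a salicylaldehyde-derived enoate, the established entry to 3-substituted chroman-4-ones. The Breslow intermediate adds 6-exo-trig to the β-carbon of the enoate, and the chiral triazolylidene selects the enoate face in this C–C bond-forming step, which sets C3. Keeping the base substoichiometric to the salt limits enolisation of the product.

Step 5
Reactants: 7 ethyl 2-[(3S)-6-(3-methylbut-2-enyl)-4-oxo-7-(triisopropylsilyloxy)chroman-3-yl]acetate
Product: 9 (3S,4S)-3-(2-hydroxyethyl)-6-(3-methylbut-2-enyl)-7-(triisopropylsilyloxy)chroman-4-ol, via cis-hydroxy ester 8 (not isolated)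
Conditions: LiBH(s-Bu)3, THF, −78 °C; then LiAlH4, −78 → 0 °C; aq. KNaC4H4O6
Reagents that add atoms: none
Why: Diastereoselective ketone reduction followed by ester reduction in one flask. The hindered borohydride should attack C4 from the face opposite the C3 side chain and give the cis carbinol without enolising C3. LiAlH4 then reduces the ester (or any lactone formed from 8) to the primary alcohol, so the lactonisation-prone cis hydroxy ester is never isolated.

Step 6
Reactants: 9 (3S,4S)-3-(2-hydroxyethyl)-6-(3-methylbut-2-enyl)-7-(triisopropylsilyloxy)chroman-4-ol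
Product: 10 (3S,4S)-6-(3-methylbut-2-enyl)-4-(triethylsilyloxy)-3-[2-(triethylsilyloxy)ethyl]-7-(triisopropylsilyloxy)chroman
Conditions: Et3SiOTf (2.4 equiv), 2,6-lutidine, CH2Cl2, −78 → 0 °C
Reagents that add atoms: triethylsilyl trifluoromethanesulfonate, CC[Si](CC)(CC)OS(=O)(=O)C(F)(F)F
Why: Exhaustive O-silylation with a silyl triflate and a hindered base, which should reach the hindered benzylic carbinol as well as the primary one. No stereocentre is touched.

Step 7
Reactants: 10 (3S,4S)-6-(3-methylbut-2-enyl)-4-(triethylsilyloxy)-3-[2-(triethylsilyloxy)ethyl]-7-(triisopropylsilyloxy)chroman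
Product: 11 2-[(3S,4S)-6-(3-methylbut-2-enyl)-4-(triethylsilyloxy)-7-(triisopropylsilyloxy)chroman-3-yl]acetaldehyde
Conditions: (COCl)2, DMSO, CH2Cl2, −78 → −40 °C; Et3N, −78 → 0 °C
Reagents that add atoms: none
Why: Swern oxidative desilylation, a known selective conversion of primary triethylsilyl ethers to aldehydes. The chlorosulfonium salt cleaves the unhindered primary Si–O bond to the alkoxysulfonium ion and Et3N then gives the aldehyde, while the hindered secondary benzylic triethylsilyl ether should stay intact.

Step 8
Reactants: 12 ethyl 5-methylhex-4-enoate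
Product: 13 N-methoxy-N,5-dimethylhex-4-enamide
Conditions: MeNH(OMe)·HCl, i-PrMgCl, THF, −20 → 0 °C
Reagents that add atoms: N,O-dimethylhydroxylamine hydrochloride, CNOC.Cl
Why: Direct Weinreb amide formation from an ester with the magnesium amide generated in the flask. The trisubstituted alkene is inert.

Step 9
Reactants: 13 N-methoxy-N,5-dimethylhex-4-enamide
Product: 14 7-methyloct-6-en-1-yn-3-one
Conditions: HC≡CMgBr, THF, 0 °C; inverse quench into cold aq. NaHSO4
Reagents that add atoms: ethynylmagnesium bromide, C#C[Mg]Br
Why: Weinreb ketone synthesis: the chelated tetrahedral adduct stops the addition at the ketone stage. The cold acidic inverse quench protonates the released hydroxylamine before it can add to the ynone.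

Step 10
Reactants: 11 2-[(3S,4S)-6-(3-methylbut-2-enyl)-4-(triethylsilyloxy)-7-(triisopropylsilyloxy)chroman-3-yl]acetaldehyde; 14 7-methyloct-6-en-1-yn-3-one
Product: 17 2-(3-methylbut-2-enyl)-4-[(3S,4S)-6-(3-methylbut-2-enyl)-4-(triethylsilyloxy)-7-(triisopropylsilyloxy)chroman-3-yl]phenol, via Michael adduct 15 (not isolated), via cyclohexadienone 16 (not isolated)
Conditions: pyrrolidine (30 mol%), AcOH (30 mol%), CHCl3, 23 → 50 °C, slow addition of 14 (1.5 equiv)
Reagents that add atoms: none
Why: Pyrrolidinium acetate converts 11 into its enamine, whose β-carbon (C1') adds to the terminal alkyne carbon of 14, the only electrophilic position of the ynone, to give enone 15 held as its iminium or dienamine; this is the amine-catalysed Michael–aldol benzannulation of aldehydes with alkynyl ketones, a known reaction type. The push–pull dienamine lets the C5'–C6' double bond equilibrate to the cis geometry, from which the enol of the α'-methylene attacks the iminium carbon C2' in a 6-(enolendo)-exo-trig closure, the only aldol mode that gives an unstrained ring. Loss of pyrrolidine forms the C2'–C3' double bond and returns the catalyst, and the 4-monosubstituted cyclohexadienone 16 tautomerises irreversibly to the phenol. No new stereocentre remains, because the transient sp3 centre at C1' is erased on aromatisation. The existing centres are not at risk, since C3 is β to the aldehyde carbon and C4 is a silyl ether, so neither enamine nor iminium formation acidifies the C3–H bond. Regiochemistry on ring B follows from connectivity: the ynone carbonyl becomes C4'–OH and its α'-carbon, which carries the prenyl group, becomes C3'. Chemoselectivity rests on buffering (the conjugate adduct of the amine with 14 can re-enter the cycle by addition–elimination) and on slow addition of 14, which limits ynone oligomerisation and double Michael addition.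

Step 11
Reactants: 17 2-(3-methylbut-2-enyl)-4-[(3S,4S)-6-(3-methylbut-2-enyl)-4-(triethylsilyloxy)-7-(triisopropylsilyloxy)chroman-3-yl]phenol
Product: 18 (3S,4S)-3-[4-(tert-butyldimethylsilyloxy)-3-(3-methylbut-2-enyl)phenyl]-6-(3-methylbut-2-enyl)-4-(triethylsilyloxy)-7-(triisopropylsilyloxy)chroman
Conditions: t-BuMe2SiCl, imidazole, DMF, 23 °C
Reagents that add atoms: tert-butylchlorodimethylsilane, CC(C)(C)[Si](C)(C)Cl
Why: Phenol O-silylation. The new phenol is capped so that the later hypervalent iodine oxidation meets no free phenol.

Step 12
Reactants: 18 (3S,4S)-3-[4-(tert-butyldimethylsilyloxy)-3-(3-methylbut-2-enyl)phenyl]-6-(3-methylbut-2-enyl)-4-(triethylsilyloxy)-7-(triisopropylsilyloxy)chroman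
Product: 19 (3S,4S)-3-[4-(tert-butyldimethylsilyloxy)-3-(3-methylbut-2-enyl)phenyl]-6-(3-methylbut-2-enyl)-7-(triisopropylsilyloxy)chroman-4-ol
Conditions: HF·pyridine, pyridine, THF, 0 °C
Reagents that add atoms: none
Why: Selective desilylation: under acidic fluoride an alkyl triethylsilyl ether is cleaved well before aryl tert-butyldimethylsilyl and triisopropylsilyl ethers. Excess pyridine keeps the medium too weakly acidic to ionise the electron-rich benzylic C4–O bond or to cyclise the prenyl groups.

Step 13
Reactants: 19 (3S,4S)-3-[4-(tert-butyldimethylsilyloxy)-3-(3-methylbut-2-enyl)phenyl]-6-(3-methylbut-2-enyl)-7-(triisopropylsilyloxy)chroman-4-ol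
Product: 20 (3S)-3-[4-(tert-butyldimethylsilyloxy)-3-(3-methylbut-2-enyl)phenyl]-6-(3-methylbut-2-enyl)-7-(triisopropylsilyloxy)chroman-4-one
Conditions: Dess–Martin periodinane, NaHCO3, CH2Cl2, 0 → 23 °C
Reagents that add atoms: none
Why: Dess–Martin oxidation of a secondary benzylic alcohol under buffered, non-basic conditions. The alkenes and aryl silyl ethers are inert and the C3–H bond, now α to the ketone, sees no base.

Step 14
Reactants: 20 (3S)-3-[4-(tert-butyldimethylsilyloxy)-3-(3-methylbut-2-enyl)phenyl]-6-(3-methylbut-2-enyl)-7-(triisopropylsilyloxy)chroman-4-one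
Product: 21 (3S)-7-hydroxy-3-[4-hydroxy-3-(3-methylbut-2-enyl)phenyl]-6-(3-methylbut-2-enyl)chroman-4-one
Conditions: Bu4NF, AcOH (1:1), THF, 0 °C
Reagents that add atoms: none
Why: Fluoride desilylation of both aryl silyl ethers; the O7 ether is para to the ketone and therefore activated. The acetic acid buffer should keep the medium from enolising C3, and no acid strong enough to cyclise the ortho-prenylphenols is present.

## Compound list

1 | 5-bromo-2,4-dihydroxybenzaldehyde | O=Cc1cc(Br)c(O)cc1O | starting material
2 | 5-bromo-2-hydroxy-4-(triisopropylsilyloxy)benzaldehyde | O=Cc1cc(Br)c(O[Si](C(C)C)(C(C)C)C(C)C)cc1O | intermediate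
3 | tributyl(3-methylbut-2-enyl)stannane | CCCC[Sn](CCCC)(CCCC)CC=C(C)C | starting material
4 | 2-hydroxy-5-(3-methylbut-2-enyl)-4-(triisopropylsilyloxy)benzaldehyde | O=Cc1cc(CC=C(C)C)c(O[Si](C(C)C)(C(C)C)C(C)C)cc1O | intermediate
5 | ethyl (E)-4-bromobut-2-enoate | CCOC(=O)/C=C/CBr | starting material
6 | ethyl (E)-4-[2-formyl-4-(3-methylbut-2-enyl)-5-(triisopropylsilyloxy)phenoxy]but-2-enoate | CCOC(=O)/C=C/COc1cc(O[Si](C(C)C)(C(C)C)C(C)C)c(CC=C(C)C)cc1C=O | intermediate
7 | ethyl 2-[(3S)-6-(3-methylbut-2-enyl)-4-oxo-7-(triisopropylsilyloxy)chroman-3-yl]acetate | CCOC(=O)C[C@H]1COc2cc(O[Si](C(C)C)(C(C)C)C(C)C)c(CC=C(C)C)cc2C1=O | intermediate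
8 | ethyl 2-[(3S,4S)-4-hydroxy-6-(3-methylbut-2-enyl)-7-(triisopropylsilyloxy)chroman-3-yl]acetate (cis; present as its lithium alkoxide) | CCOC(=O)C[C@H]1COc2cc(O[Si](C(C)C)(C(C)C)C(C)C)c(CC=C(C)C)cc2[C@H]1O | intermediate (not isolated)
9 | (3S,4S)-3-(2-hydroxyethyl)-6-(3-methylbut-2-enyl)-7-(triisopropylsilyloxy)chroman-4-ol (cis) | OCC[C@H]1COc2cc(O[Si](C(C)C)(C(C)C)C(C)C)c(CC=C(C)C)cc2[C@H]1O | intermediate
10 | (3S,4S)-6-(3-methylbut-2-enyl)-4-(triethylsilyloxy)-3-[2-(triethylsilyloxy)ethyl]-7-(triisopropylsilyloxy)chroman (cis) | CC[Si](CC)(CC)OCC[C@H]1COc2cc(O[Si](C(C)C)(C(C)C)C(C)C)c(CC=C(C)C)cc2[C@H]1O[Si](CC)(CC)CC | intermediate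
11 | 2-[(3S,4S)-6-(3-methylbut-2-enyl)-4-(triethylsilyloxy)-7-(triisopropylsilyloxy)chroman-3-yl]acetaldehyde (cis) | O=CC[C@H]1COc2cc(O[Si](C(C)C)(C(C)C)C(C)C)c(CC=C(C)C)cc2[C@H]1O[Si](CC)(CC)CC | intermediate
12 | ethyl 5-methylhex-4-enoate | CCOC(=O)CCC=C(C)C | starting material
13 | N-methoxy-N,5-dimethylhex-4-enamide | CON(C)C(=O)CCC=C(C)C | intermediate
14 | 7-methyloct-6-en-1-yn-3-one | C#CC(=O)CCC=C(C)C | intermediate
15 | (Z)-9-methyl-2-[(3S,4S)-6-(3-methylbut-2-enyl)-4-(triethylsilyloxy)-7-(triisopropylsilyloxy)chroman-3-yl]-5-oxodeca-3,8-dienal (both epimers at C2 of the chain; carried as its pyrrolidine iminium or dienamine) | O=CC(/C=C\C(=O)CCC=C(C)C)[C@H]1COc2cc(O[Si](C(C)C)(C(C)C)C(C)C)c(CC=C(C)C)cc2[C@H]1O[Si](CC)(CC)CC | intermediate (not isolated)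
16 | 2-(3-methylbut-2-enyl)-4-[(3S,4S)-6-(3-methylbut-2-enyl)-4-(triethylsilyloxy)-7-(triisopropylsilyloxy)chroman-3-yl]cyclohexa-2,5-dien-1-one (both epimers at the ring CH) | O=C1C=CC([C@H]2COc3cc(O[Si](C(C)C)(C(C)C)C(C)C)c(CC=C(C)C)cc3[C@H]2O[Si](CC)(CC)CC)C=C1CC=C(C)C | intermediate (not isolated)
17 | 2-(3-methylbut-2-enyl)-4-[(3S,4S)-6-(3-methylbut-2-enyl)-4-(triethylsilyloxy)-7-(triisopropylsilyloxy)chroman-3-yl]phenol (cis-4'-hydroxy-6,3'-diprenyl-4-triethylsilyloxy-7-triisopropylsilyloxyisoflavan) | CC[Si](CC)(CC)O[C@@H]1c2cc(CC=C(C)C)c(O[Si](C(C)C)(C(C)C)C(C)C)cc2OC[C@@H]1c1ccc(O)c(CC=C(C)C)c1 | intermediate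
18 | (3S,4S)-3-[4-(tert-butyldimethylsilyloxy)-3-(3-methylbut-2-enyl)phenyl]-6-(3-methylbut-2-enyl)-4-(triethylsilyloxy)-7-(triisopropylsilyloxy)chroman | CC[Si](CC)(CC)O[C@@H]1c2cc(CC=C(C)C)c(O[Si](C(C)C)(C(C)C)C(C)C)cc2OC[C@@H]1c1ccc(O[Si](C)(C)C(C)(C)C)c(CC=C(C)C)c1 | intermediate
19 | (3S,4S)-3-[4-(tert-butyldimethylsilyloxy)-3-(3-methylbut-2-enyl)phenyl]-6-(3-methylbut-2-enyl)-7-(triisopropylsilyloxy)chroman-4-ol | O[C@@H]1c2cc(CC=C(C)C)c(O[Si](C(C)C)(C(C)C)C(C)C)cc2OC[C@@H]1c1ccc(O[Si](C)(C)C(C)(C)C)c(CC=C(C)C)c1 | intermediate
20 | (3S)-3-[4-(tert-butyldimethylsilyloxy)-3-(3-methylbut-2-enyl)phenyl]-6-(3-methylbut-2-enyl)-7-(triisopropylsilyloxy)chroman-4-one | O=C1c2cc(CC=C(C)C)c(O[Si](C(C)C)(C(C)C)C(C)C)cc2OC[C@@H]1c1ccc(O[Si](C)(C)C(C)(C)C)c(CC=C(C)C)c1 | intermediate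
21 | (3S)-7-hydroxy-3-[4-hydroxy-3-(3-methylbut-2-enyl)phenyl]-6-(3-methylbut-2-enyl)chroman-4-one | CC(C)=CCc1cc([C@H]2COc3cc(O)c(CC=C(C)C)cc3C2=O)ccc1O | target

## Step count and least certain steps

Total: 14 steps. Longest linear sequence: 12 steps (steps 1 to 7 and 10 to 14, from 1 to 21); the ynone branch (steps 8 and 9) has 2 steps.

**Step 10 (key step).** The most likely failure is that conjugate addition of pyrrolidine to the terminal ynone and oligomerisation of the ynone outrun the enamine addition, or that the open-chain adduct does not reach the cis geometry and stalls before ring closure. Terminal ynones are very reactive towards secondary amines, and the closure needs the cis enone. The fallback separates ring formation from aromatisation. It sets out from 11 and 13.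
- Addition of CH2=CHMgBr to 13 should give 7-methylocta-1,6-dien-3-one F1.
- Enamine Michael addition of 11 to F1 with pyrrolidine and AcOH, then aldol condensation on warming (a Robinson-type annulation through the same α'-methylene), should give 2-(3-methylbut-2-enyl)-4-[(3S,4S)-6-(3-methylbut-2-enyl)-4-(triethylsilyloxy)-7-(triisopropylsilyloxy)chroman-3-yl]cyclohex-2-en-1-one F2.
- Kinetic deprotonation with LiN(i-Pr)2 and trapping with Me3SiCl should give the cross-conjugated trimethylsilyl dienol ether F3.
- Saegusa oxidation with Pd(OAc)2 in MeCN should give dienone 16, which tautomerises, so the route is rejoined at 17.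

**Step 4.** The most likely failure is loss of enantiopurity through base-mediated enolisation of the product in the flask, or slow turnover because the para-silyloxy group makes the aldehyde electron-rich. The fallback moves the stereochemical control to the reduction. It sets out from 6.
- An achiral triazolium salt with Et3N should give racemic ethyl 2-[6-(3-methylbut-2-enyl)-4-oxo-7-(triisopropylsilyloxy)chroman-3-yl]acetate F4.
- Asymmetric transfer hydrogenation with RuCl(p-cymene)[(S,S)-TsDPEN] (or its antipode, chosen for the (3S,4S) product) in HCO2H/Et3N should operate as a dynamic kinetic resolution, because the ketone racemises through its enol while one enantiomer is reduced faster to the cis carbinol 8.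
- Under these conditions 8 should close to the cis-fused lactone (3aS,9bS)-8-(3-methylbut-2-enyl)-7-(triisopropylsilyloxy)-3,3a,4,9b-tetrahydro-2H-furo[3,2-c]chromen-2-one F5.
- Reduction of F5 with LiAlH4 rejoins the route at 9.

**Step 2.** The most likely failure is loss of regiocontrol in the reductive elimination from the η3-prenyl palladium intermediate (reverse-prenyl isomer), or migration of the double bond into conjugation with the ring. The fallback sets out from 2.
- Stille coupling of 2 with tributyl(allyl)stannane and Pd(PPh3)4 should give 5-allyl-2-hydroxy-4-(triisopropylsilyloxy)benzaldehyde F6; the allyl group is symmetric, so no regiochemical question arises.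
- Olefin cross-metathesis of F6 with 2-methylbut-2-ene and second-generation Grubbs catalyst should convert allyl into prenyl and rejoin the route at 4.

**Step 7.** The most likely failure is partial cleavage of the secondary benzylic silyl ether, or electrophilic attack of the chlorosulfonium salt on the electron-rich ring A, while the primary ether is being activated. The fallback separates unmasking from oxidation. It sets out from 10.
- Selective solvolysis of the primary triethylsilyl ether with pyridinium p-toluenesulfonate in MeOH/CH2Cl2 at 0 °C should give 2-[(3S,4S)-6-(3-methylbut-2-enyl)-4-(triethylsilyloxy)-7-(triisopropylsilyloxy)chroman-3-yl]ethanol F7.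
- Dess–Martin oxidation of F7 with NaHCO3 rejoins the route at 11.

**Step 14.** The most likely failure is enolisation at C3 during the fluoride treatment, which would erode the enantiopurity, because the C3–H bond of the isoflavanone is both benzylic and α to the ketone. The fallback changes the order so that the last step is a neutral oxidation. It sets out from 19.
- Buffered Bu4NF/AcOH should remove both aryl silyl groups at the carbinol stage, where C3 is not acidic, to give (3S,4S)-3-[4-hydroxy-3-(3-methylbut-2-enyl)phenyl]-6-(3-methylbut-2-enyl)chroman-4,7-diol F8.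
- Oxidation of the benzylic carbinol of F8 with activated MnO2 in CH2Cl2, a reagent that prefers benzylic alcohols over phenols, arrives directly at 21.

## Further compounds

F1 | step 10 | 7-methylocta-1,6-dien-3-one | C=CC(=O)CCC=C(C)C
F2 | step 10 | 2-(3-methylbut-2-enyl)-4-[(3S,4S)-6-(3-methylbut-2-enyl)-4-(triethylsilyloxy)-7-(triisopropylsilyloxy)chroman-3-yl]cyclohex-2-en-1-one (both epimers at the ring CH) | O=C1CCC([C@H]2COc3cc(O[Si](C(C)C)(C(C)C)C(C)C)c(CC=C(C)C)cc3[C@H]2O[Si](CC)(CC)CC)C=C1CC=C(C)C
F3 | step 10 | trimethyl{[6-(3-methylbut-2-enyl)-4-[(3S,4S)-6-(3-methylbut-2-enyl)-4-(triethylsilyloxy)-7-(triisopropylsilyloxy)chroman-3-yl]cyclohexa-1,5-dien-1-yl]oxy}silane | C[Si](C)(C)OC1=CCC([C@H]2COc3cc(O[Si](C(C)C)(C(C)C)C(C)C)c(CC=C(C)C)cc3[C@H]2O[Si](CC)(CC)CC)C=C1CC=C(C)C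
F4 | step 4 | racemic ethyl 2-[6-(3-methylbut-2-enyl)-4-oxo-7-(triisopropylsilyloxy)chroman-3-yl]acetate | CCOC(=O)CC1COc2cc(O[Si](C(C)C)(C(C)C)C(C)C)c(CC=C(C)C)cc2C1=O
F5 | step 4 | (3aS,9bS)-8-(3-methylbut-2-enyl)-7-(triisopropylsilyloxy)-3,3a,4,9b-tetrahydro-2H-furo[3,2-c]chromen-2-one | O=C1C[C@H]2COc3cc(O[Si](C(C)C)(C(C)C)C(C)C)c(CC=C(C)C)cc3[C@H]2O1
F6 | step 2 | 5-allyl-2-hydroxy-4-(triisopropylsilyloxy)benzaldehyde | O=Cc1cc(CC=C)c(O[Si](C(C)C)(C(C)C)C(C)C)cc1O
F7 | step 7 | 2-[(3S,4S)-6-(3-methylbut-2-enyl)-4-(triethylsilyloxy)-7-(triisopropylsilyloxy)chroman-3-yl]ethanol | OCC[C@H]1COc2cc(O[Si](C(C)C)(C(C)C)C(C)C)c(CC=C(C)C)cc2[C@H]1O[Si](CC)(CC)CC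
F8 | step 14 | (3S,4S)-3-[4-hydroxy-3-(3-methylbut-2-enyl)phenyl]-6-(3-methylbut-2-enyl)chroman-4,7-diol | O[C@@H]1c2cc(CC=C(C)C)c(O)cc2OC[C@@H]1c1ccc(O)c(CC=C(C)C)c1
A1 | alternative 1 | (E)-1-diazo-7-methylocta-3,6-dien-2-one | [N-]=[N+]=CC(=O)/C=C/CC=C(C)C
A2 | alternative 1 | methoxyacetylene | COC#C
A3 | alternative 1 | 5-methoxy-2-(3-methylbut-2-enyl)phenol | COc1ccc(CC=C(C)C)c(O)c1
A4 | alternative 2 | 1-[4-hydroxy-3-(3-methylbut-2-enyl)phenyl]-2-[2-formyl-4-(3-methylbut-2-enyl)-5-(triisopropylsilyloxy)phenoxy]ethyl acetate | CC(=O)OC(COc1cc(O[Si](C(C)C)(C(C)C)C(C)C)c(CC=C(C)C)cc1C=O)c1ccc(O)c(CC=C(C)C)c1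
A5 | alternative 2 | 2-{2-[3-(3-methylbut-2-enyl)-4-oxocyclohexa-2,5-dien-1-ylidene]ethoxy}-5-(3-methylbut-2-enyl)-4-(triisopropylsilyloxy)benzaldehyde | O=C1C=CC(=CCOc2cc(O[Si](C(C)C)(C(C)C)C(C)C)c(CC=C(C)C)cc2C=O)C=C1CC=C(C)C
A6 | alternative 2 | (S)-4'-hydroxy-6,3'-diprenyl-7-triisopropylsilyloxyisoflavanone | O=C1c2cc(CC=C(C)C)c(O[Si](C(C)C)(C(C)C)C(C)C)cc2OC[C@@H]1c1ccc(O)c(CC=C(C)C)c1
A7 | alternative 3 | tert-butyl{4-[(2S,3R)-1-(ethynyloxy)-3-(triethylsilyloxy)pent-4-yn-2-yl]-2-(3-methylbut-2-enyl)phenoxy}dimethylsilane | CC[Si](CC)(CC)O[C@@H](C#C)[C@H](COC#C)c1ccc(O[Si](C)(C)C(C)(C)C)c(CC=C(C)C)c1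
A8 | alternative 3 | triisopropyl[(5-methylhex-4-en-1-yn-1-yl)oxy]silane | CC(C)=CCC#CO[Si](C(C)C)(C(C)C)C(C)C
A9 | alternative 3 | (3S,4R)-3-[4-(tert-butyldimethylsilyloxy)-3-(3-methylbut-2-enyl)phenyl]-6-(3-methylbut-2-enyl)-4-(triethylsilyloxy)-7-(triisopropylsilyloxy)chroman (trans) | CC[Si](CC)(CC)O[C@H]1c2cc(CC=C(C)C)c(O[Si](C(C)C)(C(C)C)C(C)C)cc2OC[C@@H]1c1ccc(O[Si](C)(C)C(C)(C)C)c(CC=C(C)C)c1
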